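**Retrosynthetic overview**

1. Target 12 ⇐ tris-MOM flavanone 11; the acetals come off last, with both prenyl groups and all oxygens already in place.
2. Ring C is opened at O1–C8a: 11 ⇐ (S)-β-hydroxy ketone 10 carrying fluorine on the future C8a. The enabling feature is that in ring A C8a is ortho to the C4 carbonyl, so O1–C8a=C4a–C4=O is a vinylogous ester built into the arene; C8a is therefore the β-carbon of an aryl ketone and takes up the C2 alkoxide by addition–elimination, the fluorine being a traceless activating and leaving group.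
3. 10 ⇐ (E)-chalcone 8 by copper-catalysed asymmetric β-borylation/oxidation (sets C2) ⇐ aryl methyl ketone 6 + aldehyde 7 (Claisen–Schmidt).
4. 6 ⇐ 5-fluororesorcinol 1 by C-acetylation, double O-allylation, regioconvergent double Claisen rearrangement, MOM protection and double cross-metathesis (allyl → prenyl).
5. Ring order: rings A and B are bought as benzenoid building blocks; ring C is the only ring made, and it is closed in step 8.

Key step: step 8

Remark: the sense of induction in step 7 is taken from simple (E)-β-aryl enones; if chalcone 8 responds in the opposite sense, the antipodal ligand is used. Compounds 1 and 7 are taken as catalogue chemicals.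

**Route**

Step 1
Reactants: 1 5-fluororesorcinol (5-fluorobenzene-1,3-diol)
Product: 2 1-(2-fluoro-4,6-dihydroxyphenyl)ethan-1-one
Conditions: AcOH, ZnCl2 (1.5 equiv), 140 °C
Reagents that add atoms: acetic acid, CC(=O)O
Why: Nencki-type Friedel–Crafts C-acylation of a resorcinol should go para to one hydroxyl and ortho to the other (here also ortho to fluorine), because the site between the two hydroxyls is the more hindered one.

Step 2
Reactants: 2 1-(2-fluoro-4,6-dihydroxyphenyl)ethan-1-one
Product: 3 1-[2-fluoro-4,6-bis(prop-2-en-1-yloxy)phenyl]ethan-1-one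
Conditions: allyl bromide (2.5 equiv), K2CO3, DMF, 60 °C
Reagents that add atoms: allyl bromide, C=CCBr
Why: Williamson etherification should allylate both phenols (the chelated one needs DMF and warming), while the phenoxide-rich ring keeps the C–F bond inert to substitution.

Step 3
Reactants: 3 1-[2-fluoro-4,6-bis(prop-2-en-1-yloxy)phenyl]ethan-1-one
Product: 4 1-[2-fluoro-4,6-dihydroxy-3,5-di(prop-2-en-1-yl)phenyl]ethan-1-one
Conditions: N,N-diethylaniline, 200 °C (sealed tube)
Reagents that add atoms: none
Why: The thermal aromatic Claisen rearrangement is regioconvergent here: the 6-O-allyl group can only reach C5, the 4-O-allyl group C3 or C5, and if C5 is already taken the second allyl group is relayed to C3 by a para-Claisen (Claisen–Cope) sequence, so every pathway should end at the 3,5-diallyl pattern.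

Step 4
Reactants: 4 1-[2-fluoro-4,6-dihydroxy-3,5-di(prop-2-en-1-yl)phenyl]ethan-1-one
Product: 5 1-[2-fluoro-4,6-bis(methoxymethoxy)-3,5-di(prop-2-en-1-yl)phenyl]ethan-1-one
Conditions: NaH (2.1 equiv), MOMCl (2.4 equiv), DMF, 0 °C → rt
Reagents that add atoms: chloromethyl methyl ether, COCCl
Why: O-Alkylation of both sodium phenoxides (the hindered, chelated one included) should give base-stable MOM acetals, which also prevent ring A from becoming a deactivating phenoxide in the later substitution step.

Step 5
Reactants: 5 1-[2-fluoro-4,6-bis(methoxymethoxy)-3,5-di(prop-2-en-1-yl)phenyl]ethan-1-one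
Product: 6 1-[2-fluoro-4,6-bis(methoxymethoxy)-3,5-bis(3-methylbut-2-en-1-yl)phenyl]ethan-1-one
Conditions: 2-methyl-2-butene (excess), second-generation Grubbs catalyst RuCl2(H2IMes)(PCy3)(=CHPh) (5 mol %), CH2Cl2, 40 °C
Reagents that add atoms: 2-methyl-2-butene, CC=C(C)C
Why: Olefin cross-metathesis of the two terminal allyl groups with excess 2-methyl-2-butene is a standard way to turn C-allyl into C-prenyl arenes, and no alkene geometry arises because the new alkene carbon carries two methyl groups.

Step 6
Reactants: 6 1-[2-fluoro-4,6-bis(methoxymethoxy)-3,5-bis(3-methylbut-2-en-1-yl)phenyl]ethan-1-one; 7 4-(methoxymethoxy)benzaldehyde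
Product: 8 (2E)-1-[2-fluoro-4,6-bis(methoxymethoxy)-3,5-bis(3-methylbut-2-en-1-yl)phenyl]-3-[4-(methoxymethoxy)phenyl]prop-2-en-1-one
Conditions: KOH, EtOH/H2O, 0 °C → rt
Reagents that add atoms: none
Why: Claisen–Schmidt aldol condensation with E1cB dehydration should give the thermodynamically favoured (E)-enone, and the hindered C–F bond between the acyl and prenyl groups should survive ethanolic hydroxide at room temperature.

Step 7
Reactants: 8 (2E)-1-[2-fluoro-4,6-bis(methoxymethoxy)-3,5-bis(3-methylbut-2-en-1-yl)phenyl]-3-[4-(methoxymethoxy)phenyl]prop-2-en-1-one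
Product: 10 (3S)-1-[2-fluoro-4,6-bis(methoxymethoxy)-3,5-bis(3-methylbut-2-en-1-yl)phenyl]-3-hydroxy-3-[4-(methoxymethoxy)phenyl]propan-1-one, via β-boryl ketone 9 (not isolated)
Conditions: CuCl (3 mol %), NaOt-Bu (6 mol %), (R,Sp)-Josiphos [(R)-1-[(Sp)-2-(diphenylphosphino)ferrocenyl]ethyldicyclohexylphosphine] (4 mol %), B2pin2 (1.1 equiv), MeOH (2 equiv), THF, rt; then NaBO3·4H2O, THF/H2O, rt
Reagents that add atoms: bis(pinacolato)diboron, CC1(C)OB(OC1(C)C)B1OC(C)(C)C(C)(C)O1 (boron of 9); sodium perborate, [Na+].[Na+].O[B-]1(O)OO[B-](O)(O)OO1 (hydroxyl oxygen of 10)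
Why: In this copper-catalysed asymmetric conjugate borylation of an (E)-β-aryl enone the chiral bisphosphine–Cu–Bpin complex adds boron to one face of C3 (catalyst control), and stereoretentive perborate oxidation of the C–B bond should then give the (S)-alcohol while the isolated trisubstituted alkenes, the aryl fluoride and the MOM ethers stay untouched.

Step 8
Reactants: 10 (3S)-1-[2-fluoro-4,6-bis(methoxymethoxy)-3,5-bis(3-methylbut-2-en-1-yl)phenyl]-3-hydroxy-3-[4-(methoxymethoxy)phenyl]propan-1-one
Product: 11 (2S)-5,7-bis(methoxymethoxy)-2-[4-(methoxymethoxy)phenyl]-6,8-bis(3-methylbut-2-en-1-yl)-2,3-dihydro-4H-chromen-4-one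
Conditions: NaN(SiMe3)2 (0.98 equiv), THF, −78 °C; then DMPU, −78 → 0 °C
Reagents that add atoms: none
Why: Kinetic O-deprotonation at −78 °C gives the C2 alkoxide, which adds to C8a of ring A (ipso to fluorine, β to the C4 carbonyl) to form a Meisenheimer anion delocalised into the C4 enolate, and loss of fluoride as NaF re-aromatises ring A, i.e. an intramolecular SNAr O-arylation. The closest known reaction type is the base-mediated cyclisation of 2-fluoroaryl ketones bearing a tethered oxygen nucleophile to chromanones and chromones, and the event is the arene counterpart of the addition–elimination that closes the dihydropyranone ring in Mukaiyama-aldol-type hetero-Diels–Alder sequences of 1-methoxy-3-silyloxy dienes. Ring C closes in a 6-endo-trig addition–elimination mode across the C4a=C8a bond. No new stereocentre is formed: C2 keeps the (S) configuration set in step 7 because only its O–H bond reacts and the C2–O bond is never broken. The step needs chemoselectivity for cyclisation over retro-aldol cleavage and E1cB dehydration, which the substrate secures through six-membered intramolecular delivery, ortho-acyl activation reinforced inductively by the meta OMOM groups at C5 and C7, and fluoride as the fastest SNAr leaving group, while the single C–F bond removes any site-selectivity question. The base is consumed as NaF, so none is left to open the product by retro-oxa-Michael reaction.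

Step 9
Reactants: 11 (2S)-5,7-bis(methoxymethoxy)-2-[4-(methoxymethoxy)phenyl]-6,8-bis(3-methylbut-2-en-1-yl)-2,3-dihydro-4H-chromen-4-one
Product: 12 (2S)-5,7-dihydroxy-2-(4-hydroxyphenyl)-6,8-bis(3-methylbut-2-en-1-yl)-2,3-dihydro-4H-chromen-4-one (6,8-diprenylnaringenin)
Conditions: 3 M aq. HCl, MeOH, 45 °C
Reagents that add atoms: none
Why: Acid-catalysed acetal exchange with methanol should release all three phenols as dimethoxymethane under dilute conditions of the kind routinely applied to MOM-protected prenylflavanones, and C2 is not at risk because flavanones lose configuration through base-induced ring opening, which is absent here.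

**Compound list**

1 | 5-fluororesorcinol (5-fluorobenzene-1,3-diol) | Oc1cc(O)cc(F)c1 | starting material
2 | 1-(2-fluoro-4,6-dihydroxyphenyl)ethan-1-one | CC(=O)c1c(O)cc(O)cc1F | intermediate
3 | 1-[2-fluoro-4,6-bis(prop-2-en-1-yloxy)phenyl]ethan-1-one | CC(=O)c1c(OCC=C)cc(OCC=C)cc1F | intermediate
4 | 1-[2-fluoro-4,6-dihydroxy-3,5-di(prop-2-en-1-yl)phenyl]ethan-1-one | CC(=O)c1c(O)c(CC=C)c(O)c(CC=C)c1F | intermediate
5 | 1-[2-fluoro-4,6-bis(methoxymethoxy)-3,5-di(prop-2-en-1-yl)phenyl]ethan-1-one | CC(=O)c1c(OCOC)c(CC=C)c(OCOC)c(CC=C)c1F | intermediate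
6 | 1-[2-fluoro-4,6-bis(methoxymethoxy)-3,5-bis(3-methylbut-2-en-1-yl)phenyl]ethan-1-one | CC(=O)c1c(OCOC)c(CC=C(C)C)c(OCOC)c(CC=C(C)C)c1F | intermediate
7 | 4-(methoxymethoxy)benzaldehyde | COCOc1ccc(C=O)cc1 | starting material
8 | (2E)-1-[2-fluoro-4,6-bis(methoxymethoxy)-3,5-bis(3-methylbut-2-en-1-yl)phenyl]-3-[4-(methoxymethoxy)phenyl]prop-2-en-1-one | COCOc1ccc(/C=C/C(=O)c2c(OCOC)c(CC=C(C)C)c(OCOC)c(CC=C(C)C)c2F)cc1 | intermediate
9 | (3S)-1-[2-fluoro-4,6-bis(methoxymethoxy)-3,5-bis(3-methylbut-2-en-1-yl)phenyl]-3-[4-(methoxymethoxy)phenyl]-3-(4,4,5,5-tetramethyl-1,3,2-dioxaborolan-2-yl)propan-1-one (β-boryl ketone, not isolated) | CC(C)=CCc1c(OCOC)c(CC=C(C)C)c(F)c(C(=O)C[C@@H](c2ccc(OCOC)cc2)B2OC(C)(C)C(C)(C)O2)c1OCOC | intermediate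
10 | (3S)-1-[2-fluoro-4,6-bis(methoxymethoxy)-3,5-bis(3-methylbut-2-en-1-yl)phenyl]-3-hydroxy-3-[4-(methoxymethoxy)phenyl]propan-1-one | CC(C)=CCc1c(OCOC)c(CC=C(C)C)c(F)c(C(=O)C[C@@H](c2ccc(OCOC)cc2)O)c1OCOC | intermediate
11 | (2S)-5,7-bis(methoxymethoxy)-2-[4-(methoxymethoxy)phenyl]-6,8-bis(3-methylbut-2-en-1-yl)-2,3-dihydro-4H-chromen-4-one | CC(C)=CCc1c(OCOC)c(CC=C(C)C)c2c(c1OCOC)C(=O)C[C@@H](c1ccc(OCOC)cc1)O2 | intermediate
12 | (2S)-5,7-dihydroxy-2-(4-hydroxyphenyl)-6,8-bis(3-methylbut-2-en-1-yl)-2,3-dihydro-4H-chromen-4-one (6,8-diprenylnaringenin) | CC(C)=CCc1c(O)c(CC=C(C)C)c2c(c1O)C(=O)C[C@@H](c1ccc(O)cc1)O2 | target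

**Step count**

Total: 9 steps. Longest linear sequence: 9 steps (1 → 12); aldehyde 7 is bought.

**Steps most likely to fail**

Step 8. Retro-aldol cleavage or E1cB dehydration of the alkoxide may outrun ring closure, and retro-aldol/re-aldol would erode the configuration at C2. The fallback sets out from 10 and returns at 11, closing the same O1–C8a bond at the diketone oxidation level, where no carbinol stereocentre or β-hydroxyl is exposed to base. Dess–Martin periodinane (CH2Cl2, NaHCO3, rt) should oxidise 10 to the 1,3-diketone 1-[2-fluoro-4,6-bis(methoxymethoxy)-3,5-bis(3-methylbut-2-en-1-yl)phenyl]-3-[4-(methoxymethoxy)phenyl]propane-1,3-dione F1. K2CO3 in DMF at 60 °C should then cyclise it through the enolate oxygen by SNAr, the classical chromone closure of 2-fluoroaryl 1,3-diketones, to the flavone 5,7-bis(methoxymethoxy)-2-[4-(methoxymethoxy)phenyl]-6,8-bis(3-methylbut-2-en-1-yl)-4H-chromen-4-one F2. Copper hydride-catalysed asymmetric conjugate reduction of the C2=C3 bond (Cu(OAc)2, the DTBM-SEGPHOS antipode that gives (2S), (EtO)2MeSiH, t-BuOH, toluene) should set C2 and return to 11.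

Step 7. Facial selectivity may be poor or the conjugate addition sluggish, because the enone carbonyl is twisted out of the plane of the di-ortho-substituted ring A. The fallback sets out from 8 and returns at 10, introducing the oxygen by asymmetric nucleophilic epoxidation in place of borylation. Juliá–Colonna epoxidation (poly-D-leucine, urea–hydrogen peroxide, DBU, THF) should give the trans-epoxy ketone [2-fluoro-4,6-bis(methoxymethoxy)-3,5-bis(3-methylbut-2-en-1-yl)phenyl][(2S,3R)-3-[4-(methoxymethoxy)phenyl]oxiran-2-yl]methanone F3. Regioselective reductive cleavage of its Cα–O bond with sodium phenylselenolate made from PhSeSePh and NaBH4 (EtOH, AcOH, 0 °C) should give 10 with the benzylic C–O bond intact.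

Step 3. At 200 °C the ortho-allylphenols may cyclise to dihydrobenzofurans, or the para-relay of the second allyl group may stay incomplete. The fallback sets out from 2 and returns at 6, bypassing 3, 4 and 5 by direct C-prenylation. Treatment of 2 with prenyl bromide (2.2 equiv) and DBU in THF (0 °C → rt), the known but lower-yielding C-alkylation of acylresorcinols, should give 1-[2-fluoro-4,6-dihydroxy-3,5-bis(3-methylbut-2-en-1-yl)phenyl]ethan-1-one F4. NaH/MOMCl in DMF should then convert it into 6.

**Further compounds**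

F1 | step 8 | 1-[2-fluoro-4,6-bis(methoxymethoxy)-3,5-bis(3-methylbut-2-en-1-yl)phenyl]-3-[4-(methoxymethoxy)phenyl]propane-1,3-dione | CC(C)=CCc1c(OCOC)c(CC=C(C)C)c(F)c(C(=O)CC(=O)c2ccc(OCOC)cc2)c1OCOC
F2 | step 8 | 5,7-bis(methoxymethoxy)-2-[4-(methoxymethoxy)phenyl]-6,8-bis(3-methylbut-2-en-1-yl)-4H-chromen-4-one | CC(C)=CCc1c(OCOC)c(CC=C(C)C)c2c(c1OCOC)C(=O)C=C(c1ccc(OCOC)cc1)O2
F3 | step 7 | [2-fluoro-4,6-bis(methoxymethoxy)-3,5-bis(3-methylbut-2-en-1-yl)phenyl][(2S,3R)-3-[4-(methoxymethoxy)phenyl]oxiran-2-yl]methanone | CC(C)=CCc1c(OCOC)c(CC=C(C)C)c(F)c(C(=O)[C@H]2O[C@@H]2c3ccc(OCOC)cc3)c1OCOC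
F4 | step 3 | 1-[2-fluoro-4,6-dihydroxy-3,5-bis(3-methylbut-2-en-1-yl)phenyl]ethan-1-one | CC(=O)c1c(O)c(CC=C(C)C)c(O)c(CC=C(C)C)c1F
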